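**Retrosynthetic overview**
1. Target ⇐ cis-fused 2-ketone 20: the C2 ketone is reduced and angeloylated, and C15 is carried as a silyl ether and oxidised last.
2. Ring B, the C9–C10 bond and the C7=C8 double bond come from one anionic oxy-Cope rearrangement; the enabling feature is the C2 oxygen of ring A, which makes C9=C8–C7–C2(O)–C1=C10 a 3-oxy-1,5-diene once a temporary C2–C7 bond bridges ring A into a bicyclo[2.2.2]octene (17).
3. 17 ⇐ ketone 13 (enol triflate and methyl coupling fix the E alkene that later decides C9) ⇐ amide 6 + Grignard reagent 12 from (R)-citronellol (source of C13).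
4. Bicycle ⇐ asymmetric Diels–Alder reaction of the isophorone silyl dienol ether 3 with acryloyl imide 4 (sets C5 and, through the bridge, C10 and C9).
5. Ring order: ring A (isophorone) → temporary bicyclo[2.2.2]octene → ring B by the rearrangement, which opens the bridge again.

Key step: step 11

Remark: decalin compounds carry labdane numbering (ring carbons C1–C10, chain C11–C15, C17 on C8, C20 on C10) with every descriptor explicit and the ring fusion cis; the sense of induction in step 2 is assumed to follow the usual model for this catalyst.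

**Step 1**
Reactants: 1 isophorone (3,5,5-trimethylcyclohex-2-en-1-one)
Product: 3 triethyl[(3,5,5-trimethylcyclohexa-1,3-dien-1-yl)oxy]silane, via bromomagnesium dienolate 2 (not isolated)
Conditions: MeMgBr, FeCl3 (5 mol %), Et2O, 0 °C; then Et3SiCl, Et3N, DMPU, 0 °C → rt
Reagents that add atoms: chlorotriethylsilane, CC[Si](Cl)(CC)CC
Why: Iron-catalysed γ-deprotonation of the enone by the Grignard reagent should give the linearly conjugated (thermodynamic) dienolate, and O-silylation (silyl dienol ether formation) then gives the 1-silyloxy-1,3-diene whose termini are the future C2 and C5; no stereocentre is formed.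

**Step 2**
Reactants: 3 triethyl[(3,5,5-trimethylcyclohexa-1,3-dien-1-yl)oxy]silane; 4 3-acryloyl-1,3-oxazolidin-2-one
Product: 5 3-{[(1R,2S,4R)-5,8,8-trimethyl-1-(triethylsilyloxy)bicyclo[2.2.2]oct-5-en-2-yl]carbonyl}-1,3-oxazolidin-2-one (acyl group endo, on the side of the C5=C6 bridge)
Conditions: [Cu((S,S)-t-Bu-box)](SbF6)2 (10 mol %; t-Bu-box = 2,2'-(propane-2,2-diyl)bis(4-tert-butyl-4,5-dihydrooxazole)), CH2Cl2, −40 → 0 °C
Reagents that add atoms: none
Why: Catalytic asymmetric Diels–Alder reaction of an achiral diene, in which the imide chelated to the square-planar divalent copper complex is attacked on the re face of its α-carbon, the silyloxy group directs the acyl-bearing carbon to the oxygenated terminus (ortho rule) and the endo rule places the acyl group beside the new C5=C6 bridge, so that C1, C2 and C4 of the bicycle (later C2, C7 and C5) should be set as 1R,2S,4R in one event.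

**Step 3**
Reactants: 5 the imide from step 2
Product: 6 (1R,2S,4R)-N-methoxy-N,5,8,8-tetramethyl-1-(triethylsilyloxy)bicyclo[2.2.2]oct-5-ene-2-carboxamide
Conditions: MeNH(OMe)·HCl, AlMe3, CH2Cl2, 0 °C → rt
Reagents that add atoms: N,O-dimethylhydroxylamine hydrochloride, Cl.CNOC
Why: Aminolysis of the imide by the aluminium amide formed in the flask (Weinreb amide synthesis) cleaves the exocyclic acyl–nitrogen bond and touches no stereocentre.

**Step 4**
Reactants: 7 (R)-citronellol ((3R)-3,7-dimethyloct-6-en-1-ol)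
Product: 8 triisopropyl{[(3R)-3,7-dimethyloct-6-en-1-yl]oxy}silane
Conditions: i-Pr3SiCl, imidazole, DMF, rt
Reagents that add atoms: chlorotriisopropylsilane, CC(C)[Si](Cl)(C(C)C)C(C)C
Why: Silyl ether protection of the primary alcohol with a group that should survive Grignard formation, strong base and dissolving metal; the C13 stereocentre comes from the chiral pool.

**Step 5**
Reactants: 8 the silyl ether from step 4
Product: 10 (4R)-4-methyl-6-(triisopropylsilyloxy)hexan-1-ol, via aldehyde 9 (not isolated)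
Conditions: O3, CH2Cl2/MeOH, −78 °C; then NaBH4, −78 °C → rt
Reagents that add atoms: ozone, [O-][O+]=O
Why: Ozonolysis of the trisubstituted alkene with reductive borohydride work-up removes the isopropylidene unit and leaves a primary alcohol at the future C9 without touching C13.

**Step 6**
Reactants: 10 (4R)-4-methyl-6-(triisopropylsilyloxy)hexan-1-ol
Product: 11 {[(3R)-6-iodo-3-methylhexyl]oxy}triisopropylsilane
Conditions: I2, PPh3, imidazole, CH2Cl2, 0 °C → rt
Reagents that add atoms: iodine, II
Why: Appel-type iodination, an SN2 displacement of the alkoxyphosphonium ion at a primary carbon.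

**Step 7**
Reactants: 11 the iodide from step 6; 6 the N-methoxy-N-methylamide from step 3
Product: 13 (5R)-5-methyl-1-[(1R,2S,4R)-5,8,8-trimethyl-1-(triethylsilyloxy)bicyclo[2.2.2]oct-5-en-2-yl]-7-(triisopropylsilyloxy)heptan-1-one, via Grignard reagent 12 (not isolated)
Conditions: Mg, THF, 40 °C; then 6, THF, 0 °C → rt
Reagents that add atoms: none
Why: Weinreb ketone synthesis, in which the primary Grignard reagent adds once and the chelated adduct collapses only on work-up, joining the fragments through the C8–C9 bond.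

**Step 8**
Reactants: 13 the ketone from step 7
Product: 15 (1Z,5R)-5-methyl-1-[(1R,2S,4R)-5,8,8-trimethyl-1-(triethylsilyloxy)bicyclo[2.2.2]oct-5-en-2-yl]-7-(triisopropylsilyloxy)hept-1-en-1-yl trifluoromethanesulfonate, via potassium enolate 14 (not isolated)
Conditions: KN(SiMe3)2, THF, −78 °C; then PhNTf2, −78 → 0 °C
Reagents that add atoms: N-phenylbis(trifluoromethanesulfonimide), O=S(=O)(N(c1ccccc1)S(=O)(=O)C(F)(F)F)C(F)(F)F
Why: Kinetic deprotonation at the unhindered C9 methylene should give the Z enolate, in which the chain avoids allylic strain with the bulky bicyclic substituent, and enol triflate formation fixes the geometry that later decides C9.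

**Step 9**
Reactants: 15 the enol triflate from step 8
Product: 16 triethyl{[(1R,2R,4R)-5,8,8-trimethyl-2-[(2E,6R)-6-methyl-8-(triisopropylsilyloxy)oct-2-en-2-yl]bicyclo[2.2.2]oct-5-en-1-yl]oxy}silane
Conditions: MeMgBr, Fe(acac)3 (5 mol %), THF/NMP, −30 °C
Reagents that add atoms: methylmagnesium bromide, C[Mg]Br
Why: Iron-catalysed Kumada-type cross-coupling of the enol triflate should replace triflate by methyl (C17) with retention of alkene geometry, giving the E trisubstituted alkene.

**Step 10**
Reactants: 16 the bis-silyl ether from step 9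
Product: 17 (1R,2R,4R)-5,8,8-trimethyl-2-[(2E,6R)-6-methyl-8-(triisopropylsilyloxy)oct-2-en-2-yl]bicyclo[2.2.2]oct-5-en-1-ol
Conditions: PPTS, MeOH, 40 °C
Reagents that add atoms: none
Why: Acid-catalysed methanolysis (selective silyl ether cleavage) removes the triethylsilyl group from the bridgehead oxygen, which cannot ionise, while the far more acid-stable primary triisopropylsilyl ether should stay.

**Step 11**
Reactants: 17 the bridgehead alcohol from step 10
Product: 20 (5R,9R,10S,13R)-15-(triisopropylsilyloxy)labd-7-en-2-one, via potassium alkoxide 18 (not isolated), via potassium enolate 19 (not isolated)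
Conditions: KH, 18-crown-6, THF, 0 → 50 °C
Reagents that add atoms: none
Why: KH with 18-crown-6 gives the bridgehead alkoxide 18, whose 3-oxido-1,5-diene C9=C8–C7–C2(O−)–C1=C10 undergoes an anionic oxy-Cope ([3,3]-sigmatropic) rearrangement: the C2–C7 bond breaks, the C9–C10 bond and the C7=C8 double bond form, and enolate 19 gives ketone 20 on aqueous work-up. The closest known reaction type is the anionic oxy-Cope rearrangement of endo-vinyl bicyclo[2.2.2]oct-5-enols to cis-fused octalones, here with the oxygen on the bridgehead end of the breaking bond. Ring B is the only ring closed, by suprafacial bonding of C9 to C10 through the boat-shaped six-centre transition state that the bicyclic frame enforces, while the temporary bridge ring opens and releases its strain. C10 becomes quaternary with the new bond on the face of C1=C10 that carries the C6–C7 bridge, so it is cis to the C5–C6 bond and the fusion is cis with C5 fixed since step 2; C9 is set by the E geometry of C8=C9, which in the boat places H-9 on the side of the C10 methyl group (9R). The step needs the alkenyl group endo (only then can C9 reach C10; secured by the endo rule in step 2), a single alkene geometry (steps 8 and 9) and rearrangement in preference to simple cleavage of the alkoxide, which the close intramolecular arrangement and the moderate temperature should favour; a [1,3] shift would have to form a cyclobutane and is excluded.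

**Step 12**
Reactants: 20 the ketone from step 11
Product: 21 (2S,5R,9R,10S,13R)-15-(triisopropylsilyloxy)labd-7-en-2-ol
Conditions: Li, NH3 (l), THF, MeOH, −78 °C
Reagents that add atoms: none
Why: Dissolving-metal reduction of the ketone should give the thermodynamically preferred equatorial 2α-alcohol (2S), because an axial hydroxyl on the β face of C2 would be syn-axial to the methyl groups on C4 and C10.

**Step 13**
Reactants: 21 the alcohol from step 12; 22 angelic acid ((2Z)-2-methylbut-2-enoic acid)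
Product: 24 (2S,5R,9R,10S,13R)-15-(triisopropylsilyloxy)labd-7-en-2-yl (2Z)-2-methylbut-2-enoate, via mixed anhydride 23 (not isolated)
Conditions: 2,4,6-trichlorobenzoyl chloride, Et3N, toluene, rt; then 21, 75 °C
Reagents that add atoms: none
Why: Yamaguchi-type mixed-anhydride esterification without a nucleophilic catalyst acylates the secondary alcohol at the less hindered angeloyl carbonyl with retention at C2 and should avoid the Z to E isomerisation that nucleophilic catalysts cause.

**Step 14**
Reactants: 24 the angelate from step 13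
Product: 25 (2S,5R,9R,10S,13R)-15-hydroxylabd-7-en-2-yl (2Z)-2-methylbut-2-enoate
Conditions: HF·pyridine, pyridine, THF, 0 °C → rt
Reagents that add atoms: none
Why: Fluoride-mediated cleavage of the primary silyl ether under buffered conditions that should leave the angelate and the trisubstituted alkene untouched.

**Step 15**
Reactants: 25 the primary alcohol from step 14
Product: 27 (2S,5R,9R,10S,13R)-2-[(2Z)-2-methylbut-2-enoyloxy]labd-7-en-15-oic acid (CNP0248298.1), via aldehyde 26 (not isolated)
Conditions: TEMPO (20 mol %), PhI(OAc)2, MeCN/H2O, rt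
Reagents that add atoms: water, O
Why: Nitroxyl-catalysed oxidation with a hypervalent iodine oxidant takes the primary alcohol through the aldehyde hydrate to the carboxylic acid without touching the secondary ester or either alkene.

**Compound list**
1 | isophorone (3,5,5-trimethylcyclohex-2-en-1-one) | CC1=CC(=O)CC(C)(C)C1 | starting material
2 | bromomagnesium 3,5,5-trimethylcyclohexa-1,3-dien-1-olate | Br[Mg]OC1=CC(C)=CC(C)(C)C1 | intermediate
3 | triethyl[(3,5,5-trimethylcyclohexa-1,3-dien-1-yl)oxy]silane | CC[Si](CC)(CC)OC1=CC(C)=CC(C)(C)C1 | intermediate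
4 | 3-acryloyl-1,3-oxazolidin-2-one | C=CC(=O)N1CCOC1=O | starting material
5 | 3-{[(1R,2S,4R)-5,8,8-trimethyl-1-(triethylsilyloxy)bicyclo[2.2.2]oct-5-en-2-yl]carbonyl}-1,3-oxazolidin-2-one | O=C(N1CCOC1=O)[C@H]2C[C@H]3C(C)=C[C@]2(O[Si](CC)(CC)CC)CC3(C)C | intermediate
6 | (1R,2S,4R)-N-methoxy-N,5,8,8-tetramethyl-1-(triethylsilyloxy)bicyclo[2.2.2]oct-5-ene-2-carboxamide | CON(C)C(=O)[C@H]2C[C@H]3C(C)=C[C@]2(O[Si](CC)(CC)CC)CC3(C)C | intermediate
7 | (R)-citronellol ((3R)-3,7-dimethyloct-6-en-1-ol) | CC(C)=CCC[C@@H](C)CCO | starting material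
8 | triisopropyl{[(3R)-3,7-dimethyloct-6-en-1-yl]oxy}silane | CC(C)=CCC[C@@H](C)CCO[Si](C(C)C)(C(C)C)C(C)C | intermediate
9 | (4R)-4-methyl-6-(triisopropylsilyloxy)hexanal | O=CCC[C@@H](C)CCO[Si](C(C)C)(C(C)C)C(C)C | intermediate
10 | (4R)-4-methyl-6-(triisopropylsilyloxy)hexan-1-ol | OCCC[C@@H](C)CCO[Si](C(C)C)(C(C)C)C(C)C | intermediate
11 | {[(3R)-6-iodo-3-methylhexyl]oxy}triisopropylsilane | ICCC[C@@H](C)CCO[Si](C(C)C)(C(C)C)C(C)C | intermediate
12 | [(4R)-4-methyl-6-(triisopropylsilyloxy)hexyl]magnesium iodide | I[Mg]CCC[C@@H](C)CCO[Si](C(C)C)(C(C)C)C(C)C | intermediate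
13 | (5R)-5-methyl-1-[(1R,2S,4R)-5,8,8-trimethyl-1-(triethylsilyloxy)bicyclo[2.2.2]oct-5-en-2-yl]-7-(triisopropylsilyloxy)heptan-1-one | O=C(CCC[C@@H](C)CCO[Si](C(C)C)(C(C)C)C(C)C)[C@H]2C[C@H]3C(C)=C[C@]2(O[Si](CC)(CC)CC)CC3(C)C | intermediate
14 | potassium (1Z,5R)-enolate of 13 (deprotonated at C9) | [K+].[O-]/C(=C\CC[C@@H](C)CCO[Si](C(C)C)(C(C)C)C(C)C)[C@H]2C[C@H]3C(C)=C[C@]2(O[Si](CC)(CC)CC)CC3(C)C | intermediate
15 | (1Z,5R)-5-methyl-1-[(1R,2S,4R)-5,8,8-trimethyl-1-(triethylsilyloxy)bicyclo[2.2.2]oct-5-en-2-yl]-7-(triisopropylsilyloxy)hept-1-en-1-yl trifluoromethanesulfonate | FC(F)(F)S(=O)(=O)O/C(=C\CC[C@@H](C)CCO[Si](C(C)C)(C(C)C)C(C)C)[C@H]2C[C@H]3C(C)=C[C@]2(O[Si](CC)(CC)CC)CC3(C)C | intermediate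
16 | triethyl{[(1R,2R,4R)-5,8,8-trimethyl-2-[(2E,6R)-6-methyl-8-(triisopropylsilyloxy)oct-2-en-2-yl]bicyclo[2.2.2]oct-5-en-1-yl]oxy}silane | C/C(=C\CC[C@@H](C)CCO[Si](C(C)C)(C(C)C)C(C)C)[C@H]2C[C@H]3C(C)=C[C@]2(O[Si](CC)(CC)CC)CC3(C)C | intermediate
17 | (1R,2R,4R)-5,8,8-trimethyl-2-[(2E,6R)-6-methyl-8-(triisopropylsilyloxy)oct-2-en-2-yl]bicyclo[2.2.2]oct-5-en-1-ol | C/C(=C\CC[C@@H](C)CCO[Si](C(C)C)(C(C)C)C(C)C)[C@H]2C[C@H]3C(C)=C[C@]2(O)CC3(C)C | intermediate
18 | potassium alkoxide of 17 | [K+].C/C(=C\CC[C@@H](C)CCO[Si](C(C)C)(C(C)C)C(C)C)[C@H]2C[C@H]3C(C)=C[C@]2([O-])CC3(C)C | intermediate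
19 | potassium C1=C2 enolate of 20 | [K+].[O-]C=1CC(C)(C)[C@H]2CC=C(C)[C@@H](CC[C@@H](C)CCO[Si](C(C)C)(C(C)C)C(C)C)[C@@]2(C)C=1 | intermediate
20 | (5R,9R,10S,13R)-15-(triisopropylsilyloxy)labd-7-en-2-one (cis-fused) | O=C1CC(C)(C)[C@H]2CC=C(C)[C@@H](CC[C@@H](C)CCO[Si](C(C)C)(C(C)C)C(C)C)[C@@]2(C)C1 | intermediate
21 | (2S,5R,9R,10S,13R)-15-(triisopropylsilyloxy)labd-7-en-2-ol | O[C@H]1CC(C)(C)[C@H]2CC=C(C)[C@@H](CC[C@@H](C)CCO[Si](C(C)C)(C(C)C)C(C)C)[C@@]2(C)C1 | intermediate
22 | angelic acid ((2Z)-2-methylbut-2-enoic acid) | C/C=C(/C)C(=O)O | starting material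
23 | (2Z)-2-methylbut-2-enoic 2,4,6-trichlorobenzoic anhydride | C/C=C(/C)C(=O)OC(=O)c1c(Cl)cc(Cl)cc1Cl | intermediate
24 | (2S,5R,9R,10S,13R)-15-(triisopropylsilyloxy)labd-7-en-2-yl (2Z)-2-methylbut-2-enoate | C/C=C(/C)C(=O)O[C@H]1CC(C)(C)[C@H]2CC=C(C)[C@@H](CC[C@@H](C)CCO[Si](C(C)C)(C(C)C)C(C)C)[C@@]2(C)C1 | intermediate
25 | (2S,5R,9R,10S,13R)-15-hydroxylabd-7-en-2-yl (2Z)-2-methylbut-2-enoate | C/C=C(/C)C(=O)O[C@H]1CC(C)(C)[C@H]2CC=C(C)[C@@H](CC[C@@H](C)CCO)[C@@]2(C)C1 | intermediate
26 | (2S,5R,9R,10S,13R)-15-oxolabd-7-en-2-yl (2Z)-2-methylbut-2-enoate | C/C=C(/C)C(=O)O[C@H]1CC(C)(C)[C@H]2CC=C(C)[C@@H](CC[C@@H](C)CC=O)[C@@]2(C)C1 | intermediate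
27 | (2S,5R,9R,10S,13R)-2-[(2Z)-2-methylbut-2-enoyloxy]labd-7-en-15-oic acid (CNP0248298.1) | C/C=C(/C)C(=O)O[C@H]1CC(C)(C)[C@H]2CC=C(C)[C@@H](CC[C@@H](C)CC(=O)O)[C@@]2(C)C1 | target

**Totals and risks**
Total step count: 15. Longest linear sequence: 12 steps (steps 1–3 and 7–15 from isophorone, or steps 4–15 from (R)-citronellol).

Steps most likely to fail:

Step 2. The Lewis acid may steer the silyl dienol ether into a stepwise conjugate addition with loss of the silyl group instead of ring closure, and facial discrimination may be poor with this hindered diene. The fallback sets out from 3 and comes back at 6; it uses no Lewis acid and secures the absolute configuration by a covalent auxiliary and separation. (4R)-4-Benzyl-1,3-oxazolidin-2-one is N-acylated (n-BuLi, acryloyl chloride, THF, −78 °C) to (4R)-3-acryloyl-4-benzyl-1,3-oxazolidin-2-one F1. Heating F1 with 3 (toluene, 110 °C) should give the endo adducts as two diastereomers, from which (4R)-4-benzyl-3-{[(1R,2S,4R)-5,8,8-trimethyl-1-(triethylsilyloxy)bicyclo[2.2.2]oct-5-en-2-yl]carbonyl}-1,3-oxazolidin-2-one F2 is separated by chromatography or crystallisation. Aminolysis of F2 under the conditions of step 3 gives 6.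

Step 11. The alkoxide may simply cleave at the C2–C7 bond and be protonated as an open-chain enone, or the crowded boat transition state that creates the quaternary C10 may not be reached before decomposition. The fallback sets out from 13 and comes back at 20; it replaces the rearrangement by an intramolecular Michael addition. Methanolysis of the triethylsilyl ether of 13 (PPTS, MeOH) followed by K2CO3 should open the β-hydroxy ketone by retro-aldol cleavage to (4R)-3,5,5-trimethyl-4-[(7R)-7-methyl-3-oxo-9-(triisopropylsilyloxy)nonyl]cyclohex-2-en-1-one F3. KOt-Bu (catalytic, t-BuOH/THF) should close ring B by addition of the C9 enolate to C10 from the face of the tether, giving the cis-fused (5R,9S,10S,13R)-15-(triisopropylsilyloxy)-17-norlabdane-2,8-dione F4, with the chain at C9 equilibrated to the equatorial position. Kinetic deprotonation at the unhindered C7 methylene (KN(SiMe3)2, THF, −78 °C) and trapping with PhNTf2 gives (5R,9S,10S,13R)-2-oxo-15-(triisopropylsilyloxy)-17-norlabd-7-en-8-yl trifluoromethanesulfonate F5. Negishi coupling with MeZnCl (Pd(PPh3)4, THF) returns to 20.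

Step 12. Protonation of the reduced intermediate from the open α face may give the axial alcohol, or the ketone may couple reductively. The fallback sets out from 20 and comes back at 21; it uses kinetic hydride delivery followed by inversion. LiBH(s-Bu)3 (THF, −78 °C) should attack from the α face, away from the two axial methyl groups, and give (2R,5R,9R,10S,13R)-15-(triisopropylsilyloxy)labd-7-en-2-ol F6. A Mitsunobu reaction with 4-nitrobenzoic acid (PPh3, diisopropyl azodicarboxylate, THF) inverts C2 to (2S,5R,9R,10S,13R)-15-(triisopropylsilyloxy)labd-7-en-2-yl 4-nitrobenzoate F7. Methanolysis (K2CO3, MeOH) gives 21.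

**Further compounds**
F1 | step 2 | (4R)-3-acryloyl-4-benzyl-1,3-oxazolidin-2-one | C=CC(=O)N1[C@H](Cc2ccccc2)COC1=O
F2 | step 2 | (4R)-4-benzyl-3-{[(1R,2S,4R)-5,8,8-trimethyl-1-(triethylsilyloxy)bicyclo[2.2.2]oct-5-en-2-yl]carbonyl}-1,3-oxazolidin-2-one | O=C(N1[C@H](Cc2ccccc2)COC1=O)[C@H]3C[C@H]4C(C)=C[C@]3(O[Si](CC)(CC)CC)CC4(C)C
F3 | step 11 | (4R)-3,5,5-trimethyl-4-[(7R)-7-methyl-3-oxo-9-(triisopropylsilyloxy)nonyl]cyclohex-2-en-1-one | CC1=CC(=O)CC(C)(C)[C@H]1CCC(=O)CCC[C@@H](C)CCO[Si](C(C)C)(C(C)C)C(C)C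
F4 | step 11 | (5R,9S,10S,13R)-15-(triisopropylsilyloxy)-17-norlabdane-2,8-dione | O=C1CC(C)(C)[C@H]2CCC(=O)[C@@H](CC[C@@H](C)CCO[Si](C(C)C)(C(C)C)C(C)C)[C@@]2(C)C1
F5 | step 11 | (5R,9S,10S,13R)-2-oxo-15-(triisopropylsilyloxy)-17-norlabd-7-en-8-yl trifluoromethanesulfonate | O=C1CC(C)(C)[C@H]2CC=C(OS(=O)(=O)C(F)(F)F)[C@@H](CC[C@@H](C)CCO[Si](C(C)C)(C(C)C)C(C)C)[C@@]2(C)C1
F6 | step 12 | (2R,5R,9R,10S,13R)-15-(triisopropylsilyloxy)labd-7-en-2-ol | O[C@@H]1CC(C)(C)[C@H]2CC=C(C)[C@@H](CC[C@@H](C)CCO[Si](C(C)C)(C(C)C)C(C)C)[C@@]2(C)C1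
F7 | step 12 | (2S,5R,9R,10S,13R)-15-(triisopropylsilyloxy)labd-7-en-2-yl 4-nitrobenzoate | O=C(O[C@H]1CC(C)(C)[C@H]2CC=C(C)[C@@H](CC[C@@H](C)CCO[Si](C(C)C)(C(C)C)C(C)C)[C@@]2(C)C1)c1ccc(cc1)[N+](=O)[O-]
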